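The route rests on the C3a–C10a bond, the ring-fusion bond shared by the nine-membered carbocycle and the tetrahydrofuran (cyclonona[c]furan numbering). It is made by an Ireland–Claisen ring contraction of a 13-membered lactone: the lactone α-carbon (future C3a) and the terminus of an E-allylic ester (future C10a) join through a chair transition state. One operation closes the cyclononene, sets both fusion stereocentres trans by chirality transfer from the carbinol carbon of the lactone, and leaves a carboxyl (future C3) next to a trisubstituted alkene at future C1. The precursor is a monocyclic macrolactone that contains neither ring of the target; the tetrahydrofuran and the diene follow by selenoetherification and selenoxide elimination.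

Key step: step 17

Remark: bicyclic compounds are numbered as 1H-cyclonona[c]furan (C1, O2, C3, C3a, C4–C10, C10a). The lactones are numbered as 1-oxacyclotridecanes (O1, C2 carbonyl, C3 … C13), so lactone C3 and C11 become C3a and C10a. Compounds 1, 10, 18, 19 and 33 are taken as commercial.

Step 1
Reactants: 1 geraniol
Product: 2 [(2S,3S)-3-methyl-3-(4-methylpent-3-en-1-yl)oxiran-2-yl]methanol
Conditions: Ti(OiPr)4 (5 mol%), L-(+)-diethyl tartrate (6 mol%), tBuOOH, 4 Å molecular sieves, CH2Cl2, −20 °C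
Reagents that add atoms: tert-butyl hydroperoxide, CC(C)(C)OO
Why: Sharpless asymmetric epoxidation acts only on the allylic alkene and, with the L-(+)-tartrate, should give the (2S,3S)-epoxide, whose quaternary carbon becomes C8 (S) of the target.

Step 2
Reactants: 2 [(2S,3S)-3-methyl-3-(4-methylpent-3-en-1-yl)oxiran-2-yl]methanol
Product: 3 (2S,3R)-3-(chloromethyl)-2-methyl-2-(4-methylpent-3-en-1-yl)oxirane
Conditions: PPh3, CCl4, NaHCO3, reflux
Reagents that add atoms: tetrachloromethane, ClC(Cl)(Cl)Cl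
Why: Appel chlorination of the primary alcohol under buffered conditions leaves the epoxide and its stereocentres untouched.

Step 3
Reactants: 3 (2S,3R)-3-(chloromethyl)-2-methyl-2-(4-methylpent-3-en-1-yl)oxirane
Product: 5 (4S)-4,8-dimethylnon-7-en-2-yn-4-ol, via dilithium alkynide alkoxide 4 (not isolated)
Conditions: n-BuLi (3.3 equiv), THF, −40 °C; then MeI, DMPU, −40 °C → rt
Reagents that add atoms: iodomethane, CI
Why: base-induced double elimination of a 2,3-epoxy chloride gives the alkynyl carbinol with the carbinol C–O bond intact (configuration retained), and the lithium acetylide is C-methylated in the same flask.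

Step 4
Reactants: 5 (4S)-4,8-dimethylnon-7-en-2-yn-4-ol
Product: 6 tert-butyl{[(4S)-4,8-dimethylnon-7-en-2-yn-4-yl]oxy}dimethylsilane
Conditions: tBuMe2SiOTf, 2,6-lutidine, CH2Cl2, 0 °C → rt
Reagents that add atoms: tert-butyldimethylsilyl triflate, CC(C)(C)[Si](C)(C)OS(=O)(=O)C(F)(F)F
Why: silyl triflate silylation protects the hindered tertiary propargylic alcohol as an ether that should survive all steps up to step 20.

Step 5
Reactants: 6 tert-butyl{[(4S)-4,8-dimethylnon-7-en-2-yn-4-yl]oxy}dimethylsilane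
Product: 8 (4S)-4-[(tert-butyldimethylsilyl)oxy]-4-methylhept-5-ynal, via secondary ozonide 7 (not isolated)
Conditions: O3, CH2Cl2, −78 °C, stopped at consumption of the alkene; then Me2S, −78 °C → rt
Reagents that add atoms: ozone, [O-][O+]=O
Why: ozonolysis with reductive work-up cleaves the electron-rich trisubstituted alkene much faster than the internal alkyne and gives the aldehyde carbon that becomes C10a.

Step 6
Reactants: 8 (4S)-4-[(tert-butyldimethylsilyl)oxy]-4-methylhept-5-ynal
Product: 9 tert-butyldimethyl{[(4S)-4-methylocta-2,7-diyn-4-yl]oxy}silane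
Conditions: dimethyl (1-diazo-2-oxopropyl)phosphonate, K2CO3, MeOH, 0 °C → rt
Reagents that add atoms: dimethyl (1-diazo-2-oxopropyl)phosphonate, COP(=O)(OC)C(=[N+]=[N-])C(C)=O
Why: Ohira–Bestmann (Seyferth–Gilbert) homologation converts the aldehyde into the terminal alkyne under mild base; the new carbon becomes C1.

Step 7
Reactants: 10 4-methylpent-3-enoic acid
Product: 12 N-methoxy-N,4-dimethylpent-3-enamide, via acyl imidazole 11 (not isolated)
Conditions: 1,1'-carbonyldiimidazole, CH2Cl2, rt; then MeNH(OMe)·HCl, rt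
Reagents that add atoms: N,O-dimethylhydroxylamine hydrochloride, CNOC.Cl
Why: Weinreb amide formation through the acyl imidazole avoids base strong enough to move the β,γ-alkene into conjugation.

Step 8
Reactants: 9 tert-butyldimethyl{[(4S)-4-methylocta-2,7-diyn-4-yl]oxy}silane; 12 N-methoxy-N,4-dimethylpent-3-enamide
Product: 14 (10S)-10-[(tert-butyldimethylsilyl)oxy]-2,10-dimethyltridec-2-ene-6,11-diyn-5-one, via lithium acetylide 13 (not isolated)
Conditions: n-BuLi, THF, −78 °C; then 12, −78 → 0 °C; aqueous work-up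
Reagents that add atoms: none
Why: acylation of a lithium acetylide with a Weinreb amide stops at the ketone because the chelated tetrahedral adduct survives until work-up; only the terminal alkyne is deprotonated.

Step 9
Reactants: 14 (10S)-10-[(tert-butyldimethylsilyl)oxy]-2,10-dimethyltridec-2-ene-6,11-diyn-5-one
Product: 15 (5S,10S)-10-[(tert-butyldimethylsilyl)oxy]-2,10-dimethyltridec-2-ene-6,11-diyn-5-ol
Conditions: Ru[(S,S)-TsNCHPhCHPhNH](p-cymene) (1 mol%), iPrOH, rt
Reagents that add atoms: none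
Why: Noyori asymmetric transfer hydrogenation of an alkynyl ketone, with the alkyne as the π-group, should give the (5S)-propargylic alcohol with the (S,S)-catalyst; base-free conditions keep the skipped enone from conjugating.

Step 10
Reactants: 15 (5S,10S)-10-[(tert-butyldimethylsilyl)oxy]-2,10-dimethyltridec-2-ene-6,11-diyn-5-ol
Product: 16 (5S,6Z,10S)-10-[(tert-butyldimethylsilyl)oxy]-2,10-dimethyl-6-(tributylstannyl)trideca-2,6-dien-11-yn-5-ol
Conditions: [Cp*RuCl]4 (2 mol%), Bu3SnH (1.1 equiv), CH2Cl2, rt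
Reagents that add atoms: tributyltin hydride, CCCC[SnH](CCCC)CCCC
Why: hydroxyl-directed trans-hydrostannation (O–H···Cl–Ru hydrogen bond) delivers tin to the alkyne carbon next to the carbinol and hydrogen anti to it, so the C8 chain ends cis to tin; the silyl-capped alkyne has no directing hydroxyl and should react more slowly.

Step 11
Reactants: 16 (5S,6Z,10S)-10-[(tert-butyldimethylsilyl)oxy]-2,10-dimethyl-6-(tributylstannyl)trideca-2,6-dien-11-yn-5-ol
Product: 17 methyl (2Z,6S)-6-[(tert-butyldimethylsilyl)oxy]-2-[(1S)-1-hydroxy-4-methylpent-3-en-1-yl]-6-methylnon-2-en-7-ynoate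
Conditions: Pd(OAc)2 (5 mol%), AsPh3 (10 mol%), 1,4-benzoquinone (1.5 equiv), CO (1 atm), MeOH, rt
Reagents that add atoms: carbon monoxide, [C-]#[O+]; methanol, CO
Why: hydroxyl-assisted oxidative methoxycarbonylation of the alkenylstannane replaces tin by CO2Me with retention, giving the alkene geometry (chain trans to the carbinol carbon) that the chair Claisen needs.

Step 12
Reactants: 18 3-chloro-2-(chloromethyl)prop-1-ene; 19 prop-1-yn-1-ylmagnesium bromide
Product: 20 5-(chloromethyl)hex-5-en-2-yne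
Conditions: 19 added to 18 (3 equiv), CuI (5 mol%), THF, 0 °C → rt
Reagents that add atoms: none
Why: copper-catalysed coupling of an alkynyl Grignard reagent with an allylic chloride; SN2 and SN2' attack give the same product on this symmetrical electrophile, and the excess of 18 limits double substitution.

Step 13
Reactants: 20 5-(chloromethyl)hex-5-en-2-yne
Product: 22 3-methylidenehept-5-ynoic acid, via allylic Grignard reagent 21 (not isolated)
Conditions: Mg, THF, 0 °C (slow addition); then CO2, −40 °C → rt; aq. HCl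
Reagents that add atoms: carbon dioxide, O=C=O
Why: Grignard carboxylation; the two termini of the 2-substituted allyl unit are equivalent, so α and γ attack give the same β,γ-unsaturated acid.

Step 14
Reactants: 17 methyl (2Z,6S)-6-[(tert-butyldimethylsilyl)oxy]-2-[(1S)-1-hydroxy-4-methylpent-3-en-1-yl]-6-methylnon-2-en-7-ynoate; 22 3-methylidenehept-5-ynoic acid
Product: 23 methyl (2Z,6S)-6-[(tert-butyldimethylsilyl)oxy]-6-methyl-2-{(1S)-4-methyl-1-[(3-methylidenehept-5-ynoyl)oxy]pent-3-en-1-yl}non-2-en-7-ynoate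
Conditions: DCC, DMAP (0.1 equiv), CH2Cl2, 0 °C
Reagents that add atoms: none
Why: Steglich esterification acylates the secondary allylic alcohol with retention at carbon; the low temperature limits migration of the β,γ-alkene of the acid.

Step 15
Reactants: 23 methyl (2Z,6S)-6-[(tert-butyldimethylsilyl)oxy]-6-methyl-2-{(1S)-4-methyl-1-[(3-methylidenehept-5-ynoyl)oxy]pent-3-en-1-yl}non-2-en-7-ynoate
Product: 24 methyl (8S,11Z,13S)-8-[(tert-butyldimethylsilyl)oxy]-8-methyl-4-methylidene-13-(3-methylbut-2-en-1-yl)-2-oxo-1-oxacyclotridec-11-en-6-yne-12-carboxylate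
Conditions: Mo(≡C-C6H4-4-OMe)(OSiPh3)3 (5 mol%), 5 Å molecular sieves, toluene (2 mM), 80 °C
Reagents that add atoms: none
Why: ring-closing alkyne metathesis of the two methyl-capped alkynes, driven by trapping of but-2-yne on the sieves, forms the 13-membered cycloalkyne and tolerates esters, alkenes and silyl ethers.

Step 16
Reactants: 24 methyl (8S,11Z,13S)-8-[(tert-butyldimethylsilyl)oxy]-8-methyl-4-methylidene-13-(3-methylbut-2-en-1-yl)-2-oxo-1-oxacyclotridec-11-en-6-yne-12-carboxylate
Product: 25 methyl (6Z,8S,11Z,13S)-8-[(tert-butyldimethylsilyl)oxy]-8-methyl-4-methylidene-13-(3-methylbut-2-en-1-yl)-2-oxo-1-oxacyclotrideca-6,11-diene-12-carboxylate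
Conditions: H2 (1 atm), Pd/CaCO3 poisoned with Pb(OAc)2, quinoline, EtOAc, rt
Reagents that add atoms: none
Why: Lindlar semihydrogenation adds hydrogen syn to the alkyne only and gives the (6Z)-alkene that becomes C6=C7 of the target.

Step 17
Reactants: 25 methyl (6Z,8S,11Z,13S)-8-[(tert-butyldimethylsilyl)oxy]-8-methyl-4-methylidene-13-(3-methylbut-2-en-1-yl)-2-oxo-1-oxacyclotrideca-6,11-diene-12-carboxylate
Product: 28 (1R,2S,5S,6Z)-5-[(tert-butyldimethylsilyl)oxy]-2-[(2Z)-1-methoxy-6-methyl-1-oxohepta-2,5-dien-2-yl]-5-methyl-9-methylidenecyclonon-6-ene-1-carboxylic acid, via silyl ketene acetal 26 (not isolated), via trimethylsilyl ester 27 (not isolated)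
Conditions: LiN(iPr)2 (1.3 equiv), THF–DMPU (4:1), −78 °C; Me3SiCl/Et3N, −78 °C → rt, then 50 °C; 1 M aq. HCl
Reagents that add atoms: none
Why: LiN(iPr)2 removes the doubly activated C3–H of lactone 25 (α to the lactone carbonyl and allylic to the C4 methylidene; the C12 enoate has no α-hydrogen), Me3SiCl traps the enolate as the (Z)-O-silyl ketene acetal 26, and 26 undergoes the [3,3]-sigmatropic shift through a chair to silyl ester 27; the closest known reaction type is the Ireland–Claisen ring contraction of macrocyclic allylic lactones. The step closes the nine-membered carbocycle by joining lactone C3 to C11 while the C13–O1 bond breaks, a 13-to-9 ring contraction in which the two termini are held in the six-atom chair array, so the closure is sigmatropic and not an exo or endo attack. C3a and C10a are set together: the 3-methylbut-2-enyl group on the (13S) carbinol carbon sits pseudo-equatorial and so selects the face of the C11=C12 alkene, which transfers the carbinol configuration before C13 becomes an alkene carbon. The ring chain is equatorial at both termini, because C10 is trans to C13 on the alkene and C4 is trans to O1 on the ketene acetal, and this should give the trans (3aR,10aS) relationship. The step needs enolization at C3 only, silylation faster than conjugate addition of the enolate to the enoate, the Z ketene acetal, and chair over boat; these are secured by the acidity of C3–H, silylation at −78 °C, the cosolvent DMPU, and the ester on the central allyl carbon, which would clash with the silyloxy group in a boat. The carboxyl and the new trisubstituted alkene end up where the tetrahydrofuran closure needs them.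

Step 18
Reactants: 28 (1R,2S,5S,6Z)-5-[(tert-butyldimethylsilyl)oxy]-2-[(2Z)-1-methoxy-6-methyl-1-oxohepta-2,5-dien-2-yl]-5-methyl-9-methylidenecyclonon-6-ene-1-carboxylic acid
Product: 29 {(1R,2S,5S,6Z)-5-[(tert-butyldimethylsilyl)oxy]-2-[(2Z)-1-hydroxy-6-methylhepta-2,5-dien-2-yl]-5-methyl-9-methylidenecyclonon-6-en-1-yl}methanol
Conditions: LiAlH4, Et2O, 0 °C; then H2O, aq. NaOH
Reagents that add atoms: none
Why: hydride reduction takes the carboxylic acid to the C3 alcohol and the α-substituted enoate to the allylic alcohol by 1,2-addition, without touching the stereocentres.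

Step 19
Reactants: 29 {(1R,2S,5S,6Z)-5-[(tert-butyldimethylsilyl)oxy]-2-[(2Z)-1-hydroxy-6-methylhepta-2,5-dien-2-yl]-5-methyl-9-methylidenecyclonon-6-en-1-yl}methanol
Product: 31 [(1R,3aR,6Z,8S,10aS)-8-[(tert-butyldimethylsilyl)oxy]-8-methyl-4-methylidene-1-[(1E)-4-methylpenta-1,3-dien-1-yl]-3,3a,4,5,8,9,10,10a-octahydro-1H-cyclonona[c]furan-1-yl]methanol, via selenide 30 (not isolated)
Conditions: N-(phenylseleno)phthalimide (1.2 equiv), camphorsulfonic acid (10 mol%), CH2Cl2, −40 → 0 °C; then pyridine, 30% aq. H2O2, 0 °C → rt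
Reagents that add atoms: none
Why: selenoetherification closes the tetrahydrofuran by 5-exo, Markovnikov, anti attack of the C3 hydroxyl on the seleniranium ion, with the allylic C10a–H eclipsing the alkene so that the selenium-bearing carbon ends trans to C10 and C1 should be R; selenoxide syn-elimination can then only take the allylic hydrogen and gives the (E)-diene.

Step 20
Reactants: 31 [(1R,3aR,6Z,8S,10aS)-8-[(tert-butyldimethylsilyl)oxy]-8-methyl-4-methylidene-1-[(1E)-4-methylpenta-1,3-dien-1-yl]-3,3a,4,5,8,9,10,10a-octahydro-1H-cyclonona[c]furan-1-yl]methanol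
Product: 32 (1R,3aR,6Z,8S,10aS)-1-(hydroxymethyl)-8-methyl-4-methylidene-1-[(1E)-4-methylpenta-1,3-dien-1-yl]-3,3a,4,5,8,9,10,10a-octahydro-1H-cyclonona[c]furan-8-ol
Conditions: Bu4NF (3 equiv), THF, 40 °C
Reagents that add atoms: none
Why: fluoride desilylation frees the tertiary alcohol without acid, which the dienyl-substituted tertiary ether at C1 would not tolerate.

Step 21
Reactants: 32 (1R,3aR,6Z,8S,10aS)-1-(hydroxymethyl)-8-methyl-4-methylidene-1-[(1E)-4-methylpenta-1,3-dien-1-yl]-3,3a,4,5,8,9,10,10a-octahydro-1H-cyclonona[c]furan-8-ol; 33 hexadecanoyl chloride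
Product: 34 [(1R,3aR,6Z,8S,10aS)-8-hydroxy-8-methyl-4-methylidene-1-[(1E)-4-methylpenta-1,3-dien-1-yl]-3,3a,4,5,8,9,10,10a-octahydro-1H-cyclonona[c]furan-1-yl]methyl hexadecanoate
Conditions: 33 (1.05 equiv), pyridine, DMAP (cat.), CH2Cl2, 0 °C
Reagents that add atoms: none
Why: acylation with an acid chloride should take the primary hydroxyl and leave the hindered tertiary allylic alcohol.

Compound list
1 | geraniol, (2E)-3,7-dimethylocta-2,6-dien-1-ol | CC(C)=CCC/C(C)=C/CO | starting material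
2 | [(2S,3S)-3-methyl-3-(4-methylpent-3-en-1-yl)oxiran-2-yl]methanol | OC[C@@H]1O[C@@]1(C)CCC=C(C)C | intermediate
3 | (2S,3R)-3-(chloromethyl)-2-methyl-2-(4-methylpent-3-en-1-yl)oxirane | ClC[C@@H]1O[C@@]1(C)CCC=C(C)C | intermediate
4 | dilithium (3S)-3,7-dimethyl-3-oxidooct-6-en-1-yn-1-ide | [Li]C#C[C@@](C)(O[Li])CCC=C(C)C | intermediate (not isolated)
5 | (4S)-4,8-dimethylnon-7-en-2-yn-4-ol | CC#C[C@@](C)(O)CCC=C(C)C | intermediate
6 | tert-butyl{[(4S)-4,8-dimethylnon-7-en-2-yn-4-yl]oxy}dimethylsilane | CC#C[C@@](C)(O[Si](C)(C)C(C)(C)C)CCC=C(C)C | intermediate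
7 | 5-{(3S)-3-[(tert-butyldimethylsilyl)oxy]-3-methylhex-4-yn-1-yl}-3,3-dimethyl-1,2,4-trioxolane (epimers at C5) | CC#C[C@@](C)(O[Si](C)(C)C(C)(C)C)CCC1OOC(C)(C)O1 | intermediate (not isolated)
8 | (4S)-4-[(tert-butyldimethylsilyl)oxy]-4-methylhept-5-ynal | CC#C[C@@](C)(O[Si](C)(C)C(C)(C)C)CCC=O | intermediate
9 | tert-butyldimethyl{[(4S)-4-methylocta-2,7-diyn-4-yl]oxy}silane | CC#C[C@@](C)(O[Si](C)(C)C(C)(C)C)CCC#C | intermediate
10 | 4-methylpent-3-enoic acid | CC(C)=CCC(=O)O | starting material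
11 | 1-(1H-imidazol-1-yl)-4-methylpent-3-en-1-one | CC(C)=CCC(=O)n1ccnc1 | intermediate (not isolated)
12 | N-methoxy-N,4-dimethylpent-3-enamide | CC(C)=CCC(=O)N(C)OC | intermediate
13 | {(5S)-5-[(tert-butyldimethylsilyl)oxy]-5-methylocta-1,6-diyn-1-yl}lithium | CC#C[C@@](C)(O[Si](C)(C)C(C)(C)C)CCC#C[Li] | intermediate (not isolated)
14 | (10S)-10-[(tert-butyldimethylsilyl)oxy]-2,10-dimethyltridec-2-ene-6,11-diyn-5-one | CC#C[C@@](C)(O[Si](C)(C)C(C)(C)C)CCC#CC(=O)CC=C(C)C | intermediate
15 | (5S,10S)-10-[(tert-butyldimethylsilyl)oxy]-2,10-dimethyltridec-2-ene-6,11-diyn-5-ol | CC#C[C@@](C)(O[Si](C)(C)C(C)(C)C)CCC#C[C@@H](O)CC=C(C)C | intermediate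
16 | (5S,6Z,10S)-10-[(tert-butyldimethylsilyl)oxy]-2,10-dimethyl-6-(tributylstannyl)trideca-2,6-dien-11-yn-5-ol | CC#C[C@@](C)(O[Si](C)(C)C(C)(C)C)CC/C=C(\[Sn](CCCC)(CCCC)CCCC)[C@@H](O)CC=C(C)C | intermediate
17 | methyl (2Z,6S)-6-[(tert-butyldimethylsilyl)oxy]-2-[(1S)-1-hydroxy-4-methylpent-3-en-1-yl]-6-methylnon-2-en-7-ynoate | CC#C[C@@](C)(O[Si](C)(C)C(C)(C)C)CC/C=C(\C(=O)OC)[C@@H](O)CC=C(C)C | intermediate
18 | 3-chloro-2-(chloromethyl)prop-1-ene | C=C(CCl)CCl | starting material
19 | prop-1-yn-1-ylmagnesium bromide | CC#C[Mg]Br | starting material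
20 | 5-(chloromethyl)hex-5-en-2-yne | CC#CCC(=C)CCl | intermediate
21 | (2-methylidenehex-4-yn-1-yl)magnesium chloride | CC#CCC(=C)C[Mg]Cl | intermediate (not isolated)
22 | 3-methylidenehept-5-ynoic acid | CC#CCC(=C)CC(=O)O | intermediate
23 | methyl (2Z,6S)-6-[(tert-butyldimethylsilyl)oxy]-6-methyl-2-{(1S)-4-methyl-1-[(3-methylidenehept-5-ynoyl)oxy]pent-3-en-1-yl}non-2-en-7-ynoate | CC#C[C@@](C)(O[Si](C)(C)C(C)(C)C)CC/C=C(\C(=O)OC)[C@@H](OC(=O)CC(=C)CC#CC)CC=C(C)C | intermediate
24 | methyl (8S,11Z,13S)-8-[(tert-butyldimethylsilyl)oxy]-8-methyl-4-methylidene-13-(3-methylbut-2-en-1-yl)-2-oxo-1-oxacyclotridec-11-en-6-yne-12-carboxylate (ring carbons C10 and C13 trans on the alkene) | C=C1CC#C[C@@](C)(O[Si](C)(C)C(C)(C)C)CC/C=C(\C(=O)OC)[C@H](CC=C(C)C)OC(=O)C1 | intermediate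
25 | methyl (6Z,8S,11Z,13S)-8-[(tert-butyldimethylsilyl)oxy]-8-methyl-4-methylidene-13-(3-methylbut-2-en-1-yl)-2-oxo-1-oxacyclotrideca-6,11-diene-12-carboxylate | C=C1C/C=C\[C@@](C)(O[Si](C)(C)C(C)(C)C)CC/C=C(\C(=O)OC)[C@H](CC=C(C)C)OC(=O)C1 | intermediate
26 | methyl (2Z,6Z,8S,11Z,13S)-8-[(tert-butyldimethylsilyl)oxy]-8-methyl-4-methylidene-13-(3-methylbut-2-en-1-yl)-2-[(trimethylsilyl)oxy]-1-oxacyclotrideca-2,6,11-triene-12-carboxylate | C=C1C/C=C\[C@@](C)(O[Si](C)(C)C(C)(C)C)CC/C=C(\C(=O)OC)[C@H](CC=C(C)C)O/C(O[Si](C)(C)C)=C/1 | intermediate (not isolated)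
27 | trimethylsilyl (1R,2S,5S,6Z)-5-[(tert-butyldimethylsilyl)oxy]-2-[(2Z)-1-methoxy-6-methyl-1-oxohepta-2,5-dien-2-yl]-5-methyl-9-methylidenecyclonon-6-ene-1-carboxylate | C=C1C/C=C\[C@@](C)(O[Si](C)(C)C(C)(C)C)CC[C@H](/C(C(=O)OC)=C/CC=C(C)C)[C@H]1C(=O)O[Si](C)(C)C | intermediate (not isolated)
28 | (1R,2S,5S,6Z)-5-[(tert-butyldimethylsilyl)oxy]-2-[(2Z)-1-methoxy-6-methyl-1-oxohepta-2,5-dien-2-yl]-5-methyl-9-methylidenecyclonon-6-ene-1-carboxylic acid | C=C1C/C=C\[C@@](C)(O[Si](C)(C)C(C)(C)C)CC[C@H](/C(C(=O)OC)=C/CC=C(C)C)[C@H]1C(=O)O | intermediate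
29 | {(1R,2S,5S,6Z)-5-[(tert-butyldimethylsilyl)oxy]-2-[(2Z)-1-hydroxy-6-methylhepta-2,5-dien-2-yl]-5-methyl-9-methylidenecyclonon-6-en-1-yl}methanol | C=C1C/C=C\[C@@](C)(O[Si](C)(C)C(C)(C)C)CC[C@H](/C(CO)=C/CC=C(C)C)[C@H]1CO | intermediate
30 | {(1R,3aR,6Z,8S,10aS)-8-[(tert-butyldimethylsilyl)oxy]-8-methyl-4-methylidene-1-[(1R)-4-methyl-1-(phenylselanyl)pent-3-en-1-yl]-3,3a,4,5,8,9,10,10a-octahydro-1H-cyclonona[c]furan-1-yl}methanol | C=C1C/C=C\[C@@](C)(O[Si](C)(C)C(C)(C)C)CC[C@H]2[C@H]1CO[C@]2(CO)[C@H]([Se]c3ccccc3)CC=C(C)C | intermediate (not isolated)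
31 | [(1R,3aR,6Z,8S,10aS)-8-[(tert-butyldimethylsilyl)oxy]-8-methyl-4-methylidene-1-[(1E)-4-methylpenta-1,3-dien-1-yl]-3,3a,4,5,8,9,10,10a-octahydro-1H-cyclonona[c]furan-1-yl]methanol | C=C1C/C=C\[C@@](C)(O[Si](C)(C)C(C)(C)C)CC[C@H]2[C@H]1CO[C@@]2(/C=C/C=C(C)C)CO | intermediate
32 | (1R,3aR,6Z,8S,10aS)-1-(hydroxymethyl)-8-methyl-4-methylidene-1-[(1E)-4-methylpenta-1,3-dien-1-yl]-3,3a,4,5,8,9,10,10a-octahydro-1H-cyclonona[c]furan-8-ol | C=C1C/C=C\[C@@](C)(O)CC[C@H]2[C@H]1CO[C@@]2(/C=C/C=C(C)C)CO | intermediate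
33 | hexadecanoyl chloride (palmitoyl chloride) | CCCCCCCCCCCCCCCC(=O)Cl | starting material
34 | [(1R,3aR,6Z,8S,10aS)-8-hydroxy-8-methyl-4-methylidene-1-[(1E)-4-methylpenta-1,3-dien-1-yl]-3,3a,4,5,8,9,10,10a-octahydro-1H-cyclonona[c]furan-1-yl]methyl hexadecanoate | C=C1C/C=C\[C@@](C)(O)CC[C@H]2[C@H]1CO[C@@]2(/C=C/C=C(C)C)COC(=O)CCCCCCCCCCCCCCC | target

Total step count: 21. Longest linear sequence: 18 steps (steps 1–6, 8–11 and 14–21).

Steps most likely to fail

Step 17 (key step). The lithium enolate may add in conjugate fashion to the C11=C12 enoate before it is silylated, or enolization may give the ketene acetal geometry that leads through the chair to the cis-fused acid. The fallback sets out from 25 and comes back at 28. It replaces the hard-base, silyl ketene acetal protocol by a boron-mediated ester enolate Claisen with soft enolization: Bu2BOTf and iPr2NEt in CH2Cl2 at −78 °C should give the dibutylboron ketene acetal F1 without a free metal enolate, with the geometry set by the amine and solvent. F1 should rearrange between −20 °C and room temperature to the dibutylboryl ester F2, which pH 7 buffer hydrolyses to 28.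

Step 15. Metathesis at the alkyne next to the quaternary silyloxy carbon may be slow, so that the unhindered butynyl ends dimerize and oligomers form instead of the 13-membered cycloalkyne. The fallback sets out from 17 and 22 and comes back at 24; it forms the alkyne between two molecules and closes the ring at the ester instead. Acid 22 is converted with allyl bromide and K2CO3 in DMF to the allyl ester F3. Alkyne cross-metathesis of 17 with an excess of F3 (same molybdenum alkylidyne, 5 Å sieves) should give the hydroxy allyl ester F4. Pd(PPh3)4 and morpholine free the seco acid F5, and Yamaguchi lactonization (2,4,6-trichlorobenzoyl chloride, Et3N, then DMAP, toluene, high dilution) gives 24.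

Step 19. Facial selectivity at C1 may be poor, because only the substrate decides which face of the alkene the C3 oxygen attacks, and selenium may be transferred to the 3-methylbut-2-enyl alkene instead. The fallback sets out from 29 and comes back at 34; it fixes C1 by reagent control. Sharpless epoxidation of the allylic alcohol (Ti(OiPr)4, L-(+)-diethyl tartrate, tBuOOH, −20 °C) should give the epoxy diol F6. Camphorsulfonic acid opens the epoxide 5-exo at the tertiary carbon with inversion to the tetrahydrofuran diol F7. The primary hydroxyl is acylated with 33 in pyridine at −20 °C to the palmitate F8. The Burgess reagent dehydrates the secondary alcohol toward the allylic CH2 to the silyl-protected diene ester F9, and Bu4NF gives 34.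

Further compounds
F1 | step 17 | methyl (2E,6Z,8S,11Z,13S)-8-[(tert-butyldimethylsilyl)oxy]-2-[(dibutylboranyl)oxy]-8-methyl-4-methylidene-13-(3-methylbut-2-en-1-yl)-1-oxacyclotrideca-2,6,11-triene-12-carboxylate | C=C1C/C=C\[C@@](C)(O[Si](C)(C)C(C)(C)C)CC/C=C(\C(=O)OC)[C@H](CC=C(C)C)O/C(OB(CCCC)CCCC)=C/1
F2 | step 17 | dibutylboranyl (1R,2S,5S,6Z)-5-[(tert-butyldimethylsilyl)oxy]-2-[(2Z)-1-methoxy-6-methyl-1-oxohepta-2,5-dien-2-yl]-5-methyl-9-methylidenecyclonon-6-ene-1-carboxylate | C=C1C/C=C\[C@@](C)(O[Si](C)(C)C(C)(C)C)CC[C@H](/C(C(=O)OC)=C/CC=C(C)C)[C@H]1C(=O)OB(CCCC)CCCC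
F3 | step 15 | prop-2-en-1-yl 3-methylidenehept-5-ynoate | CC#CCC(=C)CC(=O)OCC=C
F4 | step 15 | 1-methyl 14-(prop-2-en-1-yl) (2Z,6S)-6-[(tert-butyldimethylsilyl)oxy]-2-[(1S)-1-hydroxy-4-methylpent-3-en-1-yl]-6-methyl-11-methylidenetetradec-2-en-7-ynedioate | C=CCOC(=O)CC(=C)CC#C[C@@](C)(O[Si](C)(C)C(C)(C)C)CC/C=C(\C(=O)OC)[C@@H](O)CC=C(C)C
F5 | step 15 | (8S,12Z,13S)-8-[(tert-butyldimethylsilyl)oxy]-13-hydroxy-12-(methoxycarbonyl)-8,16-dimethyl-3-methylideneheptadeca-12,15-dien-6-ynoic acid | OC(=O)CC(=C)CC#C[C@@](C)(O[Si](C)(C)C(C)(C)C)CC/C=C(\C(=O)OC)[C@@H](O)CC=C(C)C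
F6 | step 19 | {(1R,2S,5S,6Z)-5-[(tert-butyldimethylsilyl)oxy]-2-[(2S,3R)-2-(hydroxymethyl)-3-(3-methylbut-2-en-1-yl)oxiran-2-yl]-5-methyl-9-methylidenecyclonon-6-en-1-yl}methanol | C=C1C/C=C\[C@@](C)(O[Si](C)(C)C(C)(C)C)CC[C@H]([C@@]3(CO)O[C@@H]3CC=C(C)C)[C@H]1CO
F7 | step 19 | (1R)-1-[(1R,3aR,6Z,8S,10aS)-8-[(tert-butyldimethylsilyl)oxy]-1-(hydroxymethyl)-8-methyl-4-methylidene-3,3a,4,5,8,9,10,10a-octahydro-1H-cyclonona[c]furan-1-yl]-4-methylpent-3-en-1-ol | C=C1C/C=C\[C@@](C)(O[Si](C)(C)C(C)(C)C)CC[C@H]2[C@H]1CO[C@]2(CO)[C@H](O)CC=C(C)C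
F8 | step 19 | {(1R,3aR,6Z,8S,10aS)-8-[(tert-butyldimethylsilyl)oxy]-1-[(1R)-1-hydroxy-4-methylpent-3-en-1-yl]-8-methyl-4-methylidene-3,3a,4,5,8,9,10,10a-octahydro-1H-cyclonona[c]furan-1-yl}methyl hexadecanoate | C=C1C/C=C\[C@@](C)(O[Si](C)(C)C(C)(C)C)CC[C@H]2[C@H]1CO[C@]2(COC(=O)CCCCCCCCCCCCCCC)[C@H](O)CC=C(C)C
F9 | step 19 | {(1R,3aR,6Z,8S,10aS)-8-[(tert-butyldimethylsilyl)oxy]-8-methyl-4-methylidene-1-[(1E)-4-methylpenta-1,3-dien-1-yl]-3,3a,4,5,8,9,10,10a-octahydro-1H-cyclonona[c]furan-1-yl}methyl hexadecanoate | C=C1C/C=C\[C@@](C)(O[Si](C)(C)C(C)(C)C)CC[C@H]2[C@H]1CO[C@@]2(/C=C/C=C(C)C)COC(=O)CCCCCCCCCCCCCCC
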